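## Structural features

The target is a bridged and fused tricycle: a ten-membered carbocycle C1–C10, an oxygen bridge from C1 to C4 that makes a cis-2,5-disubstituted tetrahydrofuran (C4 quaternary and methylated), and a butenolide (C6–O–C12(=O)–C11=C7) fused along C6–C7, whose exocyclic enol-lactone alkene C5=C6 is itself a bond of the carbocycle, with C4 and C7 on the same side. C11 carries the acetoxymethyl carbon C13, C8 a secondary ester of (2S)-2-methyloxirane-2-carboxylic acid, and C10 a tertiary alcohol with a methyl group. Four stereocentres lie on the ring: C1 (S) and C10 (R) are neighbours, C4 (R) faces C1 across the ring oxygen, and C8 (S) is 1,3 to C10 and allylic to the butenolide; the fifth sits in the epoxy acid. The fragile groups are the enol lactone (an acyl donor, opened by hydroxide or alkoxide), the C13 acetate (allylic on an electron-poor alkene, exchanged by addition–elimination and expelled by vinylogous E1cB elimination whenever C6 becomes carbanionic) and the epoxy ester. The real difficulty is closing the strained medium ring at C5=C6 in the presence of these groups, and after that the control of C8 and C10 relative to the tetrahydrofuran. The key step exploits the tetrasubstituted C7=C11 alkene with its C13 oxygen: this array is the 1,3-transposed form of a C7 carbinol next to a C11=C13 methylene, so C11, C12 and C13 of the lactone ring can come from an acrylate ester on the C6 oxygen that is joined to a C7 ketone.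

## Logic of the disconnections

25 to 22 and 24 (24 from 23): the C8–O acyl bond is cut. The epoxy ester is the most reagent-sensitive group and its acid can be bought in one enantiomeric form, so it goes on last, away from phosphines, radicals, ozone and fluoride. The forward step must acylate the secondary C8 hydroxyl and leave the tertiary C10 hydroxyl and the C13 acetate alone.

22 to 21: two O–Si bonds are cut. The C8 and C10 oxygens must be masked from steps 5 and 7 onward. The forward step needs a fluoride source that neither opens the enol lactone nor moves the acetate.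

21 to 18 (through 19 and 20): the C5=C6 alkene, which closes the ten-membered ring, is cut. It is the one ring bond that can be made from a butenolide γ-carbon and an aldehyde, both latent in 17, and the C5 aldehyde cannot enolise because C4 is quaternary. The medium ring falls back to an open chain and the vinyl group serves as the masked C5 carbonyl. The forward step needs weak base (because of the acetate) and high dilution; the ring-cis geometry is enforced by the ring.

18 to 17: the C6–Br bond is cut. C6 must become an electrophilic handle for phosphorus without a carbanion at C6. The forward step needs hydrogen abstraction at C6 and not at C8 or C13.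

17 to 15 (through 16): the C13–O bond is returned to C7 and the alkene from C7=C11 to C11=C13. This uncovers an aldol-type adduct and makes the acetate of the target the migrating group. The forward step must acetylate a hindered tertiary carbinol and relay the acetate by SN2′ and SN2 attack.

15 to 14: the C7–C11 bond is cut (key step). The lactone ring and three carbons reduce to an acrylate ester on the C6 oxygen of a hydroxy ketone. The forward step must generate the enolate only at the acrylate and must not epimerise C8.

14 to 13, to 11 and 12, to 10: the C7 carbonyl goes back to a carbinol, the acrylate C–O bond is cut, and the 1,2-diol is masked as an acetonide. The C6/C7 dioxygenation pattern is exactly that of 6. The forward steps need primary-selective acylation, oxidation without acyl migration, and acetal hydrolysis that spares both silyl ethers.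

10 to 9 to 8: the C10–CH3 bond is cut. C10 lies next to the ring oxygen, so a chelate can control the addition. The C8 oxygen must be a non-chelating silyl ether at that stage.

8 to 7, to 5 and 6: the C8–C9 bond is cut (aldol). C9 is the methyl group of a methyl ketone, and 6 supplies C6–C8; its stereocentre directs C8 and is then sacrificed as the C7 ketone. The forward step needs a kinetic enolate and Felkin selectivity.

5 to 4 to 2 to 1 (3 in passing): the acetyl group comes from glycol cleavage, the ring C1–O bond from epoxide opening, and the epoxide from an allylic alcohol made by allylic oxidation. Compound 1 supplies C1–C5, C9, C10 and the C4 stereocentre; C1 is set by reagent control. The forward steps need (E)-selective oxidation, face-selective epoxidation and 5-exo opening.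

## Other disconnections considered

Alternative 1: The cut is at C4–C5 and C1–C10, the two bonds that flank the tetrahydrofuran, and later at C6–C10 by oxygen insertion.
- Forward step: an oxyallyl cation, released from chloro ketone A1 by an alkoxide in a fluorinated alcohol, adds across the α-positions of 2-methylfuran A2 to give the oxabicyclic ketone A3. Baeyer–Villiger oxidation would then move the quaternary C10 onto oxygen with retention and leave C5–C6 as an acetic ester arm.
- In favour: the cis relation of C1 and C4 follows from the bridge and needs no reagent control. On this point it is better than the chosen plan, which sets C1 by asymmetric epoxidation. Two quaternary centres arise in one step from achiral bulk chemicals.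
- Against: A3 would form as a racemate, whereas the chosen plan takes C4 from 1. The methyl and 2-benzyloxyethyl groups on the cation terminus differ little in size, so the required C10 epimer cannot be expected to dominate, whereas the chelation of step 6 is dependable. C8 stays an unfunctionalised CH2O carbon, C7 and C11–C13 are absent, and neither the medium ring nor the acetate problem is addressed.
- Comparison: mechanistically it is a cationic cycloaddition followed by a migration, against closed-shell polar steps. Up to a C1–C10 fragment the step counts are about equal (some five against seven), but the alternative then still needs a lactone annulation of the kind of step 11 and a ring closure.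

Alternative 2: The cut is at C8–C9, made in exchange for the C1–C6 bond of a six-membered ring.
- Forward step: the potassium alkoxide of a 1,2-dialkenyl cyclohexanol undergoes an anionic oxy-Cope shift to the (E)-cyclodecenone A4, formed as its C6–C7 enolate.
- In favour: the ten-membered ring comes from ring expansion with no end-to-end cyclisation. Here the alternative is clearly better than the chosen plan, whose ring closure (step 14) is its least secure step after the key step. The C1/C10 relationship is encoded in the (E)-alkene, because epoxidation and transannular opening by the C4 oxygen amount to the anti addition that the target shows. The enolate is correctly placed for adding C11–C13 at C7.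
- Against: C8 is set by chirality transfer from ring centres that are themselves controlled only by a remote relationship to C4. The tetrahydrofuran must be made late on a flexible ring, where the face selectivity relative to C4 is not predictable. The dienolide must be annulated onto a hindered medium-ring ketone, again with a C13 oxygen present.
- Comparison: the mechanism is pericyclic against aldol-type. The step count would be about equal, perhaps slightly lower for the alternative; stereochemical reliability at C1, C8 and C10 is higher in the chosen plan.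

Alternative 3: The cut is the C5=C6 alkene, seen as the remnant of a sulfonyl bridge.
- Forward step: the eleven-membered sulfone A5 is halogenated at the acidic C6 and treated with base, so that an episulfone closes the C5–C6 bond and loses SO2 to give the ring-contracted bis-silyl ether A6.
- In favour: the ring is closed by C–S bond formation and then contracted, which tolerates strain and hindrance better than the olefination of step 14. On this point it is the better method. The alkene geometry is again dictated by the ring.
- Against: strongly basic, hydroxide-containing conditions are needed, which an allylic acetate and an enol lactone cannot be expected to survive. C13 must therefore travel as a silyl ether, and the acetate that step 12 delivers at no cost must be removed and put back. A6 is itself an enol lactone exposed to the base. Sulfur must be brought to C5, a neopentyl-type carbon next to the quaternary C4, by substitution.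
- Comparison: both plans need the same C6 functionalisation and are equal there. This disconnection competes with the ring closure of step 14, not with the lactone annulation of step 11; it would replace one step by about five and add two or three for the acetate.

Key step: step 11

Remarks on the chemistry:
- Atom numbers C1–C13 are those of the first section and are used for every intermediate.
- Written out atom by atom, 14 and 15 have the same spatial arrangement at C1, C4, C8 and C10 as 25, so no centre is inverted on the way.
- The ring closure of step 11 is, strictly, 5-(enolendo)-exo-trig.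
- The vinyl group holds one carbon more than C5 and is treated as a masked C5 aldehyde.
- Assumption: methyl (2S)-2-methyloxirane-2-carboxylate 23, D-(−)-diethyl tartrate and 1 are taken as purchasable in high enantiomeric purity.

## Route

Step 1
Reactants: 1 (R)-linalool
Product: 2 (2E,6R)-2,6-dimethylocta-2,7-diene-1,6-diol
Conditions: SeO2 (cat.), t-BuOOH, salicylic acid (cat.), CH2Cl2, 23 °C
Reagents that add atoms: tert-butyl hydroperoxide, CC(C)(C)OO (terminal oxidant; the oxygen is passed on by SeO2, O=[Se]=O)
Why: Allylic oxidation with SeO2 (ene reaction, then [2,3]-sigmatropic shift) attacks the (E)-methyl group of the trisubstituted alkene; the vinyl group has no allylic hydrogen and the tertiary alcohol is inert. No stereocentre is formed.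

Step 2
Reactants: 2 (2E,6R)-2,6-dimethylocta-2,7-diene-1,6-diol
Product: 4 (2R)-2-[(2S,5R)-5-ethenyl-5-methyloxolan-2-yl]propane-1,2-diol, via epoxy diol 3 (not isolated)
Conditions: Ti(OiPr)4 (10 mol %), D-(−)-diethyl tartrate (12 mol %), t-BuOOH, 4 Å molecular sieves, CH2Cl2, −20 °C; then camphorsulfonic acid (30 mol %), 0 °C
Reagents that add atoms: tert-butyl hydroperoxide, CC(C)(C)OO
Why: Sharpless asymmetric epoxidation of the primary allylic alcohol (the tertiary vinyl carbinol reacts far more slowly) with the D-tartrate should give the (2R,3R)-epoxide 3 by reagent control. Acid then triggers 5-exo-tet opening by the tertiary hydroxyl at the secondary epoxide carbon with inversion, which sets C1 as (S) and places the vinyl group and the side chain cis. The side-chain carbinol centre is lost in step 3.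

Step 3
Reactants: 4 (2R)-2-[(2S,5R)-5-ethenyl-5-methyloxolan-2-yl]propane-1,2-diol
Product: 5 1-[(2S,5R)-5-ethenyl-5-methyloxolan-2-yl]ethan-1-one
Conditions: NaIO4, THF/H2O, 0 → 23 °C
Reagents that add atoms: none
Why: Periodate glycol cleavage of the tertiary–primary 1,2-diol gives the methyl ketone (C10 with the future C9) and formaldehyde. The medium is near neutral, so the α-oxygenated C1 centre should not epimerise, and the vinyl group is untouched.

Step 4
Reactants: 5 1-[(2S,5R)-5-ethenyl-5-methyloxolan-2-yl]ethan-1-one; 6 (R)-glyceraldehyde acetonide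
Product: 7 (3S)-3-[(4R)-2,2-dimethyl-1,3-dioxolan-4-yl]-1-[(2S,5R)-5-ethenyl-5-methyloxolan-2-yl]-3-hydroxypropan-1-one
Conditions: LiN(iPr)2, THF, −78 °C; then 6, −78 °C; NH4Cl (aq.)
Reagents that add atoms: (R)-glyceraldehyde acetonide (6), O=C[C@H]1COC(C)(C)O1
Why: Kinetic deprotonation occurs at the methyl group and the lithium enolate undergoes aldol addition (C8–C9). Attack anti to the α-C–O bond of 6 (polar Felkin–Anh model) should favour the 7,8-anti adduct, that is (8S); the minor epimer is removed by chromatography.

Step 5
Reactants: 7 (3S)-3-[(4R)-2,2-dimethyl-1,3-dioxolan-4-yl]-1-[(2S,5R)-5-ethenyl-5-methyloxolan-2-yl]-3-hydroxypropan-1-one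
Product: 8 (3S)-3-(tert-butyldimethylsilyloxy)-3-[(4R)-2,2-dimethyl-1,3-dioxolan-4-yl]-1-[(2S,5R)-5-ethenyl-5-methyloxolan-2-yl]propan-1-one
Conditions: TBSOTf, 2,6-lutidine, CH2Cl2, −78 °C
Reagents that add atoms: tert-butyldimethylsilyl triflate, CC(C)(C)[Si](C)(C)OS(=O)(=O)C(F)(F)F
Why: Silylation with the silyl triflate and a hindered pyridine base at low temperature protects the β-hydroxy ketone without retro-aldol cleavage or elimination. A silyl ether is chosen because it does not chelate magnesium in step 6.

Step 6
Reactants: 8 (3S)-3-(tert-butyldimethylsilyloxy)-3-[(4R)-2,2-dimethyl-1,3-dioxolan-4-yl]-1-[(2S,5R)-5-ethenyl-5-methyloxolan-2-yl]propan-1-one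
Product: 9 (2R,4S)-4-(tert-butyldimethylsilyloxy)-4-[(4R)-2,2-dimethyl-1,3-dioxolan-4-yl]-2-[(2S,5R)-5-ethenyl-5-methyloxolan-2-yl]butan-2-ol
Conditions: MeMgBr, THF, −78 °C
Reagents that add atoms: methylmagnesium bromide, C[Mg]Br
Why: Grignard addition under Cram chelate control: magnesium bridges the ketone oxygen and the tetrahydrofuran oxygen, and the methyl group enters from the face of the C1 hydrogen, which should give the (10R) tertiary alcohol. The C8 silyl ether and the acetonide coordinate too weakly to compete.

Step 7
Reactants: 9 (2R,4S)-4-(tert-butyldimethylsilyloxy)-4-[(4R)-2,2-dimethyl-1,3-dioxolan-4-yl]-2-[(2S,5R)-5-ethenyl-5-methyloxolan-2-yl]butan-2-ol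
Product: 10 O10-triethylsilyl ether of 9
Conditions: TESOTf, 2,6-lutidine, CH2Cl2, 0 °C
Reagents that add atoms: triethylsilyl triflate, CC[Si](CC)(CC)OS(=O)(=O)C(F)(F)F
Why: Silyl triflate silylation of the tertiary alcohol. The C10 oxygen must be blocked because a free γ-hydroxyl would close a five-membered hemiketal onto the C7 ketone made in step 10.

Step 8
Reactants: 10 O10-triethylsilyl ether of 9
Product: 11 (2R,3S,5R)-3-(tert-butyldimethylsilyloxy)-5-[(2S,5R)-5-ethenyl-5-methyloxolan-2-yl]-5-(triethylsilyloxy)hexane-1,2-diol
Conditions: AcOH/H2O (4:1), 23 °C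
Reagents that add atoms: none
Why: Acid-catalysed hydrolysis of the terminal dioxolane. Aqueous acetic acid is chosen because the secondary TBS ether and the hindered tertiary TES ether should hydrolyse more slowly than an unhindered isopropylidene acetal.

Step 9
Reactants: 11 (2R,3S,5R)-3-(tert-butyldimethylsilyloxy)-5-[(2S,5R)-5-ethenyl-5-methyloxolan-2-yl]-5-(triethylsilyloxy)hexane-1,2-diol; 12 acryloyl chloride
Product: 13 (2R,3S,5R)-3-(tert-butyldimethylsilyloxy)-5-[(2S,5R)-5-ethenyl-5-methyloxolan-2-yl]-2-hydroxy-5-(triethylsilyloxy)hexyl prop-2-enoate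
Conditions: 12, 2,4,6-collidine, CH2Cl2, −78 → −40 °C
Reagents that add atoms: acryloyl chloride (12), C=CC(Cl)=O
Why: Acylation of the primary hydroxyl with the acid chloride and a hindered base at low temperature. The C7 hydroxyl is secondary and flanked by the C8 silyl ether, so monoacylation at O6 should prevail.

Step 10
Reactants: 13 (2R,3S,5R)-3-(tert-butyldimethylsilyloxy)-5-[(2S,5R)-5-ethenyl-5-methyloxolan-2-yl]-2-hydroxy-5-(triethylsilyloxy)hexyl prop-2-enoate
Product: 14 (3S,5R)-3-(tert-butyldimethylsilyloxy)-5-[(2S,5R)-5-ethenyl-5-methyloxolan-2-yl]-2-oxo-5-(triethylsilyloxy)hexyl prop-2-enoate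
Conditions: Dess–Martin periodinane, NaHCO3, CH2Cl2, 0 → 23 °C
Reagents that add atoms: none
Why: Dess–Martin oxidation of the secondary alcohol under bicarbonate buffer should give the α-acyloxy ketone without acyl migration or epimerisation at C8. The sacrificial C7 stereocentre is removed here.

Step 11
Reactants: 14 (3S,5R)-3-(tert-butyldimethylsilyloxy)-5-[(2S,5R)-5-ethenyl-5-methyloxolan-2-yl]-2-oxo-5-(triethylsilyloxy)hexyl prop-2-enoate
Product: 15 4-[(1S,3R)-1-(tert-butyldimethylsilyloxy)-3-[(2S,5R)-5-ethenyl-5-methyloxolan-2-yl]-3-(triethylsilyloxy)butyl]-4-hydroxy-3-methylideneoxolan-2-one (either C7 epimer)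
Conditions: PMe3 (0.5 equiv), t-BuOH/THF (1:1), 0.02 M, 23 °C
Reagents that add atoms: none
Why: Intramolecular Morita–Baylis–Hillman reaction: PMe3 adds to C13 of the acrylate, the resulting β-phosphonio ester enolate attacks the C7 ketone through C11, and proton transfer from C11 to the C7 alkoxide (relayed by t-BuOH) followed by E1cB loss of PMe3 restores C11=C13. The closest known reaction types are phosphine-catalysed cyclising Baylis–Hillman reactions of enoates and enones with tethered carbonyl groups and amine-catalysed lactone-forming versions with α-acryloyloxy aldehydes; a ketone acceptor is the less reactive case. The five-membered lactone (C7, C11, C12, O, C6) closes in a 5-(enolendo)-exo-trig mode, exo to the C7 carbonyl with the enolate C11=C12 bond inside the new ring. This mode is nominally unfavourable for enolates but also operates in base-mediated butenolide annulations of α-acyloxy ketones, so it should be feasible once the ester reaches its s-cis conformer. The only new stereocentre is the C7 carbinol; it forms without control and is erased in step 12, while C1, C4, C8 and C10 are untouched. The step needs chemoselectivity: phosphine addition to the acrylate and no enolisation of the ketone toward C8, and ring closure in preference to Rauhut–Currier oligomerisation. The substrate secures this through a ketone made unusually electrophilic by its two flanking oxygens (C6 acyloxy and C8 silyloxy), through the C10 silyl ether that prevents hemiketal formation, and through a small, weakly basic phosphine in a buffering alcohol at high dilution.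

Step 12
Reactants: 15 4-[(1S,3R)-1-(tert-butyldimethylsilyloxy)-3-[(2S,5R)-5-ethenyl-5-methyloxolan-2-yl]-3-(triethylsilyloxy)butyl]-4-hydroxy-3-methylideneoxolan-2-one
Product: 17 {4-[(1S,3R)-1-(tert-butyldimethylsilyloxy)-3-[(2S,5R)-5-ethenyl-5-methyloxolan-2-yl]-3-(triethylsilyloxy)butyl]-2-oxo-2,5-dihydrofuran-3-yl}methyl acetate, via tertiary acetate 16 (not isolated)
Conditions: Ac2O, DMAP, Et3N, CH2Cl2, 23 → 40 °C; then DABCO (30 mol %)
Reagents that add atoms: acetic anhydride, CC(=O)OC(C)=O
Why: Nucleophile-catalysed acetylation of the tertiary allylic alcohol gives 16; the amine then attacks C13 (SN2′) with loss of acetate from C7, and acetate displaces the ammonium group at C13 (SN2), the known 1,3-transposition of Baylis–Hillman acetates. The conjugated, tetrasubstituted C7=C11 butenolide is the thermodynamic sink and the C7 stereocentre disappears.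

Step 13
Reactants: 17 {4-[(1S,3R)-1-(tert-butyldimethylsilyloxy)-3-[(2S,5R)-5-ethenyl-5-methyloxolan-2-yl]-3-(triethylsilyloxy)butyl]-2-oxo-2,5-dihydrofuran-3-yl}methyl acetate
Product: 18 C6-bromide of 17 (5-bromo-2-oxo-2,5-dihydrofuran; C6 epimers)
Conditions: NBS, AIBN (cat.), K2CO3, PhCF3, 80 °C
Reagents that add atoms: N-bromosuccinimide, O=C1CCC(=O)N1Br
Why: Wohl–Ziegler bromination: the C6–H bonds are activated by the ring oxygen and by allylic overlap with C7=C11, whereas allylic strain should hold the C8–H bond in the plane of the alkene, where it gains no allylic stabilisation; the vinyl group has no allylic hydrogen. The new C6 centre forms as a mixture and is lost in step 14.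

Step 14
Reactants: 18 C6-bromide of 17
Product: 21 (1S,4R,5E,8S,10R)-13-acetoxy-8-(tert-butyldimethylsilyloxy)-1,4-epoxy-10-(triethylsilyloxy)germacra-5,7(11)-dien-12,6-olide (numbering of the first section; C4 cis to C7), via bromo aldehyde 19 (not isolated), via phosphonium bromide 20 (not isolated)
Conditions: O3, CH2Cl2, −78 °C; PPh3 (2.2 equiv), −78 → 23 °C; then slow addition to iPr2NEt in CH2Cl2 (final 0.002 M), 40 °C
Reagents that add atoms: none
Why: Ozone should cleave the vinyl group in preference to the electron-poor tetrasubstituted butenolide alkene; PPh3 reduces the ozonide to the non-enolisable aldehyde 19 and is alkylated by the allylic bromide to give 20. A hindered amine then forms the stabilised ylide, and intramolecular Wittig olefination at high dilution closes the ten-membered ring. Only the ring-cis alkene (C4 cis to C7) can be accommodated.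

Step 15
Reactants: 21 (1S,4R,5E,8S,10R)-13-acetoxy-8-(tert-butyldimethylsilyloxy)-1,4-epoxy-10-(triethylsilyloxy)germacra-5,7(11)-dien-12,6-olide
Product: 22 (1S,4R,5E,8S,10R)-13-acetoxy-1,4-epoxy-8,10-dihydroxygermacra-5,7(11)-dien-12,6-olide
Conditions: HF·pyridine, pyridine, THF, 0 → 23 °C
Reagents that add atoms: none
Why: Fluoride-mediated cleavage of both silyl ethers under buffered, mildly acidic conditions, which should leave the enol lactone, the allylic acetate and the tertiary alcohol untouched; a basic fluoride source would invite acetate migration from O13 to O8.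

Step 16
Reactants: 23 methyl (2S)-2-methyloxirane-2-carboxylate
Product: 24 potassium (2S)-2-methyloxirane-2-carboxylate
Conditions: KOH (1.0 equiv), MeOH, 0 °C; evaporation
Reagents that add atoms: potassium hydroxide, [K+].[OH-]
Why: Saponification with one equivalent of hydroxide at low temperature; the hindered 2,2-disubstituted epoxide should not be opened, and the carboxylate salt, unlike the free glycidic acid, can be dried and stored.

Step 17
Reactants: 22 (1S,4R,5E,8S,10R)-13-acetoxy-1,4-epoxy-8,10-dihydroxygermacra-5,7(11)-dien-12,6-olide; 24 potassium (2S)-2-methyloxirane-2-carboxylate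
Product: 25 (1S,4R,5E,8S,10R)-13-acetoxy-1,4-epoxy-10-hydroxy-8-[(2S)-2-methyloxirane-2-carbonyloxy]germacra-5,7(11)-dien-12,6-olide (CNP0142137.1)
Conditions: 24, 2,4,6-trichlorobenzoyl chloride, THF, 23 °C; then 22, DMAP, toluene, 0 → 23 °C
Reagents that add atoms: potassium (2S)-2-methyloxirane-2-carboxylate (24), [K+].[O-]C(=O)[C@]1(C)CO1
Why: Yamaguchi esterification through the mixed anhydride: the secondary C8 hydroxyl is acylated and the tertiary C10 hydroxyl is not. The α-centre of the acid is quaternary and cannot epimerise.

## Compound list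

1 | (R)-linalool, (3R)-3,7-dimethylocta-1,6-dien-3-ol | C=C[C@@](O)(C)CCC=C(C)C | starting material
2 | (2E,6R)-2,6-dimethylocta-2,7-diene-1,6-diol | C=C[C@@](O)(C)CC/C=C(\C)CO | intermediate
3 | [(2R,3R)-3-[(3R)-3-hydroxy-3-methylpent-4-en-1-yl]-2-methyloxiran-2-yl]methanol | C=C[C@@](O)(C)CC[C@H]1O[C@]1(C)CO | intermediate
4 | (2R)-2-[(2S,5R)-5-ethenyl-5-methyloxolan-2-yl]propane-1,2-diol | C=C[C@@]1(C)CC[C@H](O1)[C@](C)(O)CO | intermediate
5 | 1-[(2S,5R)-5-ethenyl-5-methyloxolan-2-yl]ethan-1-one | C=C[C@@]1(C)CC[C@H](O1)C(C)=O | intermediate
6 | (R)-glyceraldehyde acetonide, (4R)-2,2-dimethyl-1,3-dioxolane-4-carbaldehyde | O=C[C@H]1COC(C)(C)O1 | starting material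
7 | (3S)-3-[(4R)-2,2-dimethyl-1,3-dioxolan-4-yl]-1-[(2S,5R)-5-ethenyl-5-methyloxolan-2-yl]-3-hydroxypropan-1-one | C=C[C@@]1(C)CC[C@H](O1)C(=O)C[C@H](O)[C@H]2COC(C)(C)O2 | intermediate
8 | (3S)-3-(tert-butyldimethylsilyloxy)-3-[(4R)-2,2-dimethyl-1,3-dioxolan-4-yl]-1-[(2S,5R)-5-ethenyl-5-methyloxolan-2-yl]propan-1-one | C=C[C@@]1(C)CC[C@H](O1)C(=O)C[C@H](O[Si](C)(C)C(C)(C)C)[C@H]2COC(C)(C)O2 | intermediate
9 | (2R,4S)-4-(tert-butyldimethylsilyloxy)-4-[(4R)-2,2-dimethyl-1,3-dioxolan-4-yl]-2-[(2S,5R)-5-ethenyl-5-methyloxolan-2-yl]butan-2-ol | C=C[C@@]1(C)CC[C@H](O1)[C@](C)(O)C[C@H](O[Si](C)(C)C(C)(C)C)[C@H]2COC(C)(C)O2 | intermediate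
10 | O10-triethylsilyl ether of 9: (2R,4S)-4-(tert-butyldimethylsilyloxy)-4-[(4R)-2,2-dimethyl-1,3-dioxolan-4-yl]-2-[(2S,5R)-5-ethenyl-5-methyloxolan-2-yl]-2-(triethylsilyloxy)butane | C=C[C@@]1(C)CC[C@H](O1)[C@](C)(O[Si](CC)(CC)CC)C[C@H](O[Si](C)(C)C(C)(C)C)[C@H]2COC(C)(C)O2 | intermediate
11 | (2R,3S,5R)-3-(tert-butyldimethylsilyloxy)-5-[(2S,5R)-5-ethenyl-5-methyloxolan-2-yl]-5-(triethylsilyloxy)hexane-1,2-diol | C=C[C@@]1(C)CC[C@H](O1)[C@](C)(O[Si](CC)(CC)CC)C[C@H](O[Si](C)(C)C(C)(C)C)[C@H](O)CO | intermediate
12 | acryloyl chloride | C=CC(Cl)=O | starting material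
13 | (2R,3S,5R)-3-(tert-butyldimethylsilyloxy)-5-[(2S,5R)-5-ethenyl-5-methyloxolan-2-yl]-2-hydroxy-5-(triethylsilyloxy)hexyl prop-2-enoate | C=C[C@@]1(C)CC[C@H](O1)[C@](C)(O[Si](CC)(CC)CC)C[C@H](O[Si](C)(C)C(C)(C)C)[C@H](O)COC(=O)C=C | intermediate
14 | (3S,5R)-3-(tert-butyldimethylsilyloxy)-5-[(2S,5R)-5-ethenyl-5-methyloxolan-2-yl]-2-oxo-5-(triethylsilyloxy)hexyl prop-2-enoate | C=C[C@@]1(C)CC[C@H](O1)[C@](C)(O[Si](CC)(CC)CC)C[C@H](O[Si](C)(C)C(C)(C)C)C(=O)COC(=O)C=C | intermediate
15 | 4-[(1S,3R)-1-(tert-butyldimethylsilyloxy)-3-[(2S,5R)-5-ethenyl-5-methyloxolan-2-yl]-3-(triethylsilyloxy)butyl]-4-hydroxy-3-methylideneoxolan-2-one (either C7 epimer) | C=C[C@@]1(C)CC[C@H](O1)[C@](C)(O[Si](CC)(CC)CC)C[C@H](O[Si](C)(C)C(C)(C)C)C2(O)COC(=O)C2=C | intermediate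
16 | O7-acetate of 15 (4-acetoxy-3-methylideneoxolan-2-one) | C=C[C@@]1(C)CC[C@H](O1)[C@](C)(O[Si](CC)(CC)CC)C[C@H](O[Si](C)(C)C(C)(C)C)C2(OC(C)=O)COC(=O)C2=C | intermediate
17 | {4-[(1S,3R)-1-(tert-butyldimethylsilyloxy)-3-[(2S,5R)-5-ethenyl-5-methyloxolan-2-yl]-3-(triethylsilyloxy)butyl]-2-oxo-2,5-dihydrofuran-3-yl}methyl acetate | C=C[C@@]1(C)CC[C@H](O1)[C@](C)(O[Si](CC)(CC)CC)C[C@H](O[Si](C)(C)C(C)(C)C)C2=C(COC(C)=O)C(=O)OC2 | intermediate
18 | C6-bromide of 17: {5-bromo-4-[(1S,3R)-1-(tert-butyldimethylsilyloxy)-3-[(2S,5R)-5-ethenyl-5-methyloxolan-2-yl]-3-(triethylsilyloxy)butyl]-2-oxo-2,5-dihydrofuran-3-yl}methyl acetate (C6 epimers) | C=C[C@@]1(C)CC[C@H](O1)[C@](C)(O[Si](CC)(CC)CC)C[C@H](O[Si](C)(C)C(C)(C)C)C2=C(COC(C)=O)C(=O)OC2Br | intermediate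
19 | bromo aldehyde: {5-bromo-4-[(1S,3R)-1-(tert-butyldimethylsilyloxy)-3-[(2S,5R)-5-formyl-5-methyloxolan-2-yl]-3-(triethylsilyloxy)butyl]-2-oxo-2,5-dihydrofuran-3-yl}methyl acetate | O=C[C@@]1(C)CC[C@H](O1)[C@](C)(O[Si](CC)(CC)CC)C[C@H](O[Si](C)(C)C(C)(C)C)C2=C(COC(C)=O)C(=O)OC2Br | intermediate
20 | phosphonium bromide: the C6-triphenylphosphonium salt corresponding to 19 | O=C[C@@]1(C)CC[C@H](O1)[C@](C)(O[Si](CC)(CC)CC)C[C@H](O[Si](C)(C)C(C)(C)C)C2=C(COC(C)=O)C(=O)OC2[P+](c3ccccc3)(c4ccccc4)c5ccccc5.[Br-] | intermediate
21 | (1S,4R,5E,8S,10R)-13-acetoxy-8-(tert-butyldimethylsilyloxy)-1,4-epoxy-10-(triethylsilyloxy)germacra-5,7(11)-dien-12,6-olide | CC(=O)OCC1=C2/C(=C\[C@@]3(C)CC[C@H](O3)[C@](C)(O[Si](CC)(CC)CC)C[C@@H]2O[Si](C)(C)C(C)(C)C)OC1=O | intermediate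
22 | (1S,4R,5E,8S,10R)-13-acetoxy-1,4-epoxy-8,10-dihydroxygermacra-5,7(11)-dien-12,6-olide | CC(=O)OCC1=C2/C(=C\[C@@]3(C)CC[C@H](O3)[C@](C)(O)C[C@@H]2O)OC1=O | intermediate
23 | methyl (2S)-2-methyloxirane-2-carboxylate | COC(=O)[C@]1(C)CO1 | starting material
24 | potassium (2S)-2-methyloxirane-2-carboxylate | [K+].[O-]C(=O)[C@]1(C)CO1 | intermediate
25 | (1S,4R,5E,8S,10R)-13-acetoxy-1,4-epoxy-10-hydroxy-8-[(2S)-2-methyloxirane-2-carbonyloxy]germacra-5,7(11)-dien-12,6-olide (CNP0142137.1) | CC(=O)OCC1=C2/C(=C\[C@@]3(C)CC[C@H](O3)[C@](C)(O)C[C@@H]2OC(=O)[C@]2(C)CO2)OC1=O | target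

## Step count and least certain steps

Total step count: 17. Longest linear sequence: 16 (steps 1–15 and 17, from 1); step 16 is a one-step branch.

Step 11 (key step). The zwitterionic enolate may be drained by intermolecular Rauhut–Currier oligomerisation or by proton transfer to a phosphorus ylide before it closes onto the ketone, because the ester must reach its less populated s-cis conformer and the closure is enolendo. The basic zwitterion may also epimerise C8. The fallback sets out from 14 and replaces nucleophilic catalysis by a stoichiometric iodo-aldol cyclisation. MgI2 in CH2Cl2 at −78 → 0 °C would add iodide to C13 and hold the metal enolate against the ketone oxygen, so that the aldol closure gives the iodomethyl hydroxy lactone F1. Et3N would then remove hydrogen iodide across C11–C13 and the route is rejoined at 15.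

Step 14. Ring strain and the bulk of the phosphonium group may slow the intramolecular olefination, so that intermolecular olefination or reversible loss of acetate from the ylide (a 2-oxidofuran) takes over. The fallback sets out from 17 and needs no bromide. Ozonolysis (O3, then PPh3) would give the aldehyde F2. TBSOTf and iPr2NEt in dilute CH2Cl2 at −78 °C would form the 2-silyloxyfuran in the flask and promote an intramolecular vinylogous Mukaiyama aldol addition of C6 to C5, giving the silylated aldol F3. DBU would then eliminate the silanol across C5–C6; this exit is irreversible, whereas loss of acetate is reversible. The route is rejoined at 21.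

Step 13. Hydrogen abstraction may occur at C8–H, or bromine may add to the vinyl group, in place of substitution at C6. The fallback sets out from 17 and is polar, not radical. Soft enolisation (TBSOTf, Et3N, CH2Cl2, 0 °C) would give the 2-silyloxyfuran F4, which can only have formed by loss of a C6 proton. NBS in THF at −78 °C would then brominate the furan at C6 and return the route to 18.

Step 4. Facial selectivity may be poor, because the closed transition state of a small lithium methyl-ketone enolate distinguishes the aldehyde faces only moderately and the remote C1 centre may work against it. The fallback sets out from 5 and uses an open transition state. The trimethylsilyl enol ether F5 (LiN(iPr)2, then Me3SiCl) would be added to 6 with BF3·OEt2 in CH2Cl2 at −78 °C, a Mukaiyama aldol addition that follows the polar Felkin–Anh model more strictly. Desilylating work-up returns the route to 7.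

Step 12. Acetylation of the hindered tertiary carbinol may be incomplete, and the nucleophilic amines may reopen the ring by a retro-aldol path. The fallback sets out from 15 and moves the leaving group first. NBS and Me2S (Corey–Kim conditions, CH2Cl2, −20 °C) would convert the tertiary alcohol by SN2′ attack of bromide into the allylic bromide F6. KOAc with 18-crown-6 in MeCN would then displace bromide at C13 and return the route to 17.

## Further compounds

F1 | step 11 | 4-[(1S,3R)-1-(tert-butyldimethylsilyloxy)-3-[(2S,5R)-5-ethenyl-5-methyloxolan-2-yl]-3-(triethylsilyloxy)butyl]-4-hydroxy-3-(iodomethyl)oxolan-2-one | C=C[C@@]1(C)CC[C@H](O1)[C@](C)(O[Si](CC)(CC)CC)C[C@H](O[Si](C)(C)C(C)(C)C)C2(O)COC(=O)C2CI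
F2 | step 14 | {4-[(1S,3R)-1-(tert-butyldimethylsilyloxy)-3-[(2S,5R)-5-formyl-5-methyloxolan-2-yl]-3-(triethylsilyloxy)butyl]-2-oxo-2,5-dihydrofuran-3-yl}methyl acetate | O=C[C@@]1(C)CC[C@H](O1)[C@](C)(O[Si](CC)(CC)CC)C[C@H](O[Si](C)(C)C(C)(C)C)C2=C(COC(C)=O)C(=O)OC2
F3 | step 14 | (1S,4R,8S,10R)-13-acetoxy-5,8-bis(tert-butyldimethylsilyloxy)-1,4-epoxy-10-(triethylsilyloxy)germacr-7(11)-en-12,6-olide (C5 and C6 epimers) | CC(=O)OCC1=C2C(OC1=O)C(O[Si](C)(C)C(C)(C)C)[C@@]3(C)CC[C@H](O3)[C@](C)(O[Si](CC)(CC)CC)C[C@@H]2O[Si](C)(C)C(C)(C)C
F4 | step 13 | {2-(tert-butyldimethylsilyloxy)-4-[(1S,3R)-1-(tert-butyldimethylsilyloxy)-3-[(2S,5R)-5-ethenyl-5-methyloxolan-2-yl]-3-(triethylsilyloxy)butyl]furan-3-yl}methyl acetate | C=C[C@@]1(C)CC[C@H](O1)[C@](C)(O[Si](CC)(CC)CC)C[C@H](O[Si](C)(C)C(C)(C)C)c2coc(O[Si](C)(C)C(C)(C)C)c2COC(C)=O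
F5 | step 4 | {1-[(2S,5R)-5-ethenyl-5-methyloxolan-2-yl]ethenyloxy}trimethylsilane | C=C[C@@]1(C)CC[C@H](O1)C(=C)O[Si](C)(C)C
F6 | step 12 | 3-(bromomethyl)-4-[(1S,3R)-1-(tert-butyldimethylsilyloxy)-3-[(2S,5R)-5-ethenyl-5-methyloxolan-2-yl]-3-(triethylsilyloxy)butyl]furan-2(5H)-one | C=C[C@@]1(C)CC[C@H](O1)[C@](C)(O[Si](CC)(CC)CC)C[C@H](O[Si](C)(C)C(C)(C)C)C2=C(CBr)C(=O)OC2
A1 | alternative 1 | 5-(benzyloxy)-3-chloro-3-methylpentan-2-one (racemic; the centre is lost on ionisation) | CC(=O)C(C)(Cl)CCOCc1ccccc1
A2 | alternative 1 | 2-methylfuran | Cc1ccco1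
A3 | alternative 1 | 4-[2-(benzyloxy)ethyl]-1,4-dimethyl-8-oxabicyclo[3.2.1]oct-6-en-3-one (enantiomer and C10 epimer that map onto 25) | O=C1C[C@@]2(C)C=C[C@H](O2)[C@@]1(C)CCOCc1ccccc1
A4 | alternative 2 | (5E)-3-[(4-methoxyphenyl)methoxy]-5,9-dimethyl-9-(triethylsilyloxy)cyclodec-5-en-1-one | O=C1C[C@@H](OCc2ccc(OC)cc2)C/C(C)=C/CC[C@@](C)(O[Si](CC)(CC)CC)C1
A5 | alternative 3 | eleven-membered sulfone bridging C5 and C6, with O8 and O13 as tert-butyldimethylsilyl ethers and a free C10 hydroxyl (C6 epimers) | CC(C)(C)[Si](C)(C)OCC1=C2C(OC1=O)S(=O)(=O)C[C@@]3(C)CC[C@H](O3)[C@](C)(O)C[C@@H]2O[Si](C)(C)C(C)(C)C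
A6 | alternative 3 | 8,13-bis-O-(tert-butyldimethylsilyl) ether of the deacylated core of 25 | CC(C)(C)[Si](C)(C)OCC1=C2/C(=C\[C@@]3(C)CC[C@H](O3)[C@](C)(O)C[C@@H]2O[Si](C)(C)C(C)(C)C)OC1=O
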